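**Strategy.** Decalin numbering: C1 bears the propenyl group, C2 the acyl group, C3=C4 carries the C4 methyl, C7 the ring methyl. The cyclohexene ring is closed by a double Michael addition of malonate to a cyclohexenyl dienone; equilibration sets the trans fusion against C7. The saturated ring (C4a, C5–C8, C8a) starts as a cycloheptenone: conjugate methylation of cyclohepta-2,6-dienone sets C7, and a BF3-induced acyl shift of the derived epoxy ketone contracts the ring, forging C4a–C8a and extruding C4 as the formyl carbon on C4a. The step exploits C4, the exocyclic carbon on C4a next to C8a. A lithiated pyridine finally joins the decalin aldehyde to the epoxycyclohexyl unit.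

Key step: step 3

Remark: cyclohepta-2,6-dien-1-one is taken as a purchasable compound; otherwise it is one dehydrogenation step from cycloheptanone.

**Step 1**
Reactants: 1 cyclohepta-2,6-dien-1-one
Product: 3 (6S)-6-methylcyclohept-2-en-1-one, via methylzinc dienolate 2 (not isolated)
Conditions: Me2Zn, Cu(OTf)2 (1 mol %), binaphthol-derived bis(1-phenylethyl)amine phosphoramidite (2 mol %, enantiomer chosen to deliver the S product), toluene, −25 °C; aq. NH4Cl
Reagents that add atoms: dimethylzinc, C[Zn]C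
Why: Copper-catalysed asymmetric conjugate addition to one of the two homotopic enone units of the symmetrical dienone should stop at the mono-adduct (the zinc enolate is inert to a second addition), the chiral copper–phosphoramidite complex selecting the face and so setting C7 as S.

**Step 2**
Reactants: 3 (6S)-6-methylcyclohept-2-en-1-one
Product: 4 (4S)-4-methyl-8-oxabicyclo[5.1.0]octan-2-one (mixture of epoxide diastereomers)
Conditions: 30% H2O2, NaOH (0.2 equiv), MeOH, 0 °C
Reagents that add atoms: hydrogen peroxide, OO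
Why: Weitz–Scheffer nucleophilic epoxidation of the enone; the two epoxide centres need no control because one becomes the formyl carbon and the other the enolisable C4a in step 3.

**Step 3**
Reactants: 4 (4S)-4-methyl-8-oxabicyclo[5.1.0]octan-2-one
Product: 5 (4S)-4-methyl-2-oxocyclohexane-1-carbaldehyde (mainly as its hydroxymethylidene tautomer)
Conditions: BF3·OEt2 (0.5 equiv), benzene, 20 °C
Reagents that add atoms: none
Why: BF3 coordinates the epoxide oxygen, the C–O bond at the carbon remote from the carbonyl (future C4a) ionises, and the acyl carbon (future C8a) shifts from C4 to C4a, so that C4 becomes the formyl carbon and the seven-membered ring becomes six-membered. The closest known reaction type is the Lewis-acid rearrangement of cyclic α,β-epoxy ketones to ring-contracted β-keto aldehydes, as in isophorone oxide to 2-formyl-2,4,4-trimethylcyclopentanone. No ring is closed in the usual sense: the cyclohexane arises by a 1,2-acyl shift, a ring contraction of the cycloheptanone that forms the C4a–C8a bond. The only new stereocentre, C4a, lies between two carbonyl groups and is enolised, so it needs no control, while C7 is remote and untouched. The selectivity needed is acyl shift over hydride shift (which would give the cycloheptane-1,2-dione) and over fluorohydrin formation; the high migratory aptitude of the acyl group, the relief of seven-ring strain and the non-nucleophilic medium should secure it.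

**Step 4**
Reactants: 5 (4S)-4-methyl-2-oxocyclohexane-1-carbaldehyde
Product: 6 (5S)-5-methyl-2-[(propan-2-yloxy)methylidene]cyclohexan-1-one
Conditions: i-PrOH, TsOH (cat.), benzene, reflux, Dean–Stark trap
Reagents that add atoms: propan-2-ol, CC(C)O
Why: Acid-catalysed O-alkylation of the hydroxymethylidene tautomer gives the vinylogous ester (the standard isopropoxymethylene derivative of a 2-formyl ketone), which masks the formyl carbon and leaves the ring carbonyl as the only site for hydride.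

**Step 5**
Reactants: 6 (5S)-5-methyl-2-[(propan-2-yloxy)methylidene]cyclohexan-1-one
Product: 8 (4S)-4-methylcyclohex-1-ene-1-carbaldehyde, via allylic alcohol 7 (not isolated)
Conditions: LiAlH4, Et2O, 0 °C; then 1 M HCl, THF, 20 °C
Reagents that add atoms: water, O
Why: 1,2-Reduction of the vinylogous ester carbonyl and acid hydrolysis of the allylic enol ether with loss of water (a 1,3-carbonyl transposition of the Stork–Danheiser type) should give the conjugated enal with the double bond at C4a=C8a; no stereocentre is formed.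

**Step 6**
Reactants: 9 3,3-diethoxyprop-1-yne
Product: 10 tributyl[(1E)-3,3-diethoxyprop-1-en-1-yl]stannane
Conditions: Bu3SnH (slight excess), AIBN (cat.), 80 °C
Reagents that add atoms: tributyltin hydride, CCCC[SnH](CCCC)CCCC
Why: Radical hydrostannation of the terminal alkyne gives the β-stannyl acetal, and reversible stannyl radical addition equilibrates the alkene to the E isomer.

**Step 7**
Reactants: 10 tributyl[(1E)-3,3-diethoxyprop-1-en-1-yl]stannane; 8 (4S)-4-methylcyclohex-1-ene-1-carbaldehyde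
Product: 12 (2E)-4,4-diethoxy-1-[(4S)-4-methylcyclohex-1-en-1-yl]but-2-en-1-ol (both carbinol epimers), via vinyllithium 11 (not isolated)
Conditions: n-BuLi, THF, −78 °C; then 8, −78 °C; aq. NH4Cl
Reagents that add atoms: none
Why: Tin–lithium exchange gives the β-formylvinyl anion equivalent, which adds 1,2 to the enal; the carbinol configuration is irrelevant because it is oxidised next.

**Step 8**
Reactants: 12 (2E)-4,4-diethoxy-1-[(4S)-4-methylcyclohex-1-en-1-yl]but-2-en-1-ol
Product: 13 (2E)-4,4-diethoxy-1-[(4S)-4-methylcyclohex-1-en-1-yl]but-2-en-1-one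
Conditions: MnO2, CH2Cl2, 20 °C
Reagents that add atoms: none
Why: Allylic oxidation of the bis-allylic alcohol with MnO2 gives the cross-conjugated dienone; the acetal and both alkenes are untouched.

**Step 9**
Reactants: 13 (2E)-4,4-diethoxy-1-[(4S)-4-methylcyclohex-1-en-1-yl]but-2-en-1-one; 14 dimethyl propanedioate
Product: 16 dimethyl (2R,4aS,7S,8aS)-2-(diethoxymethyl)-7-methyl-4-oxooctahydronaphthalene-1,1(2H)-dicarboxylate, via mono-Michael adduct 15 (not isolated)
Conditions: t-BuOK (0.2 equiv), t-BuOH/THF, 20 → 50 °C, held until the isomer ratio no longer changes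
Reagents that add atoms: none
Why: Double Michael addition of the malonate to the divinyl ketone (intermolecular at C2, then 6-endo-trig at C8a) forms C1–C2 and C1–C8a, and because both additions and the enolisation at C4a are reversible under the basic conditions the product should settle as the trans-fused decalone with the C2 acetal, the C8a–C1 bond and the C7 methyl all equatorial, so that C2, C4a and C8a are set by thermodynamic control against C7.

**Step 10**
Reactants: 16 the diester decalone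
Product: 17 methyl (1R,2R,4aS,7S,8aS)-2-(diethoxymethyl)-7-methyl-4-oxodecahydronaphthalene-1-carboxylate
Conditions: LiCl, H2O, DMSO, 150 °C; then NaOMe (cat.), MeOH, 20 °C
Reagents that add atoms: none
Why: Krapcho dealkoxycarbonylation removes one ester, and base equilibration places the remaining C1 ester equatorial (trans to the C2 and C8a substituents), which sets C1.

**Step 11**
Reactants: 17 the keto ester
Product: 19 methyl (1R,2R,4aS,7S,8aS)-2-(diethoxymethyl)-7-methyl-4-{[(trifluoromethyl)sulfonyl]oxy}-1,2,4a,5,6,7,8,8a-octahydronaphthalene-1-carboxylate, via potassium enolate 18 (not isolated)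
Conditions: KN(SiMe3)2, THF, −78 °C; then PhNTf2, −78 → 0 °C
Reagents that add atoms: N-phenylbis(trifluoromethanesulfonimide), O=S(=O)(N(c1ccccc1)S(=O)(=O)C(F)(F)F)C(F)(F)F
Why: Kinetic deprotonation at the less hindered C3 methylene (not at the ring-fusion C4a) and O-triflation of the enolate should give the C3=C4 enol triflate regioselectively.

**Step 12**
Reactants: 19 the enol triflate
Product: 20 methyl (1R,2R,4aS,7S,8aS)-2-(diethoxymethyl)-4,7-dimethyl-1,2,4a,5,6,7,8,8a-octahydronaphthalene-1-carboxylate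
Conditions: MeMgBr, Fe(acac)3 (5 mol %), THF/NMP, −30 °C
Reagents that add atoms: methylmagnesium bromide, C[Mg]Br
Why: Iron-catalysed Kumada-type cross-coupling of the enol triflate with the methyl Grignard reagent installs the C4 methyl group without moving the C3=C4 double bond, the ester being tolerated at low temperature.

**Step 13**
Reactants: 20 the methyl alkene ester
Product: 21 (1R,2R,4aS,7S,8aS)-2-(diethoxymethyl)-4,7-dimethyl-1,2,4a,5,6,7,8,8a-octahydronaphthalene-1-carbaldehyde
Conditions: i-Bu2AlH (1.1 equiv), CH2Cl2, −78 °C; aq. Rochelle salt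
Reagents that add atoms: none
Why: Partial reduction of the ester through the tetrahedral aluminium hemiacetal that is stable at −78 °C should stop at the aldehyde; the acetal and the alkene are inert.

**Step 14**
Reactants: 21 the C1 aldehyde
Product: 22 (1R,2S,4aS,7S,8aR)-2-(diethoxymethyl)-4,7-dimethyl-1-[(1E)-prop-1-en-1-yl]-1,2,4a,5,6,7,8,8a-octahydronaphthalene
Conditions: 5-(ethylsulfonyl)-1-phenyl-1H-tetrazole, KN(SiMe3)2, DME, −60 → 20 °C
Reagents that add atoms: 5-(ethylsulfonyl)-1-phenyl-1H-tetrazole, CCS(=O)(=O)c1nnnn1-c1ccccc1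
Why: Julia–Kocienski olefination with the ethyl phenyltetrazolyl sulfone should give the E-propenyl group, the potassium base in DME favouring the anti adduct that eliminates to the E alkene.

**Step 15**
Reactants: 22 the propenyl acetal
Product: 23 (1R,2S,4aS,7S,8aR)-4,7-dimethyl-1-[(1E)-prop-1-en-1-yl]-1,2,4a,5,6,7,8,8a-octahydronaphthalene-2-carbaldehyde
Conditions: PPTS (cat.), acetone/H2O (10:1), 40 °C
Reagents that add atoms: water, O
Why: Mild acid hydrolysis of the acetal unmasks the C2 aldehyde, whose equatorial configuration is the thermodynamically preferred one, so enolisation does no harm.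

**Step 16**
Reactants: 24 cyclohexa-1,3-diene
Product: 25 2,3-dioxabicyclo[2.2.2]oct-5-ene
Conditions: O2, visible light, tetraphenylporphyrin (cat.), CH2Cl2, −20 °C
Reagents that add atoms: dioxygen, O=O
Why: [4+2] Cycloaddition of singlet oxygen to the cyclic diene gives the meso endoperoxide.

**Step 17**
Reactants: 25 2,3-dioxabicyclo[2.2.2]oct-5-ene
Product: 26 (4R)-4-hydroxycyclohex-2-en-1-one
Conditions: 6′-hydroxy cinchona alkaloid base (5 mol %, pseudo-enantiomer chosen for the R product), CH2Cl2, 20 °C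
Reagents that add atoms: none
Why: Kornblum–DeLaMare rearrangement under chiral base catalysis removes one of the two enantiotopic bridgehead protons and so sets the carbinol centre as R.

**Step 18**
Reactants: 26 (4R)-4-hydroxycyclohex-2-en-1-one
Product: 27 (4R)-4-{[tert-butyl(dimethyl)silyl]oxy}cyclohex-2-en-1-one
Conditions: t-BuMe2SiCl, imidazole, DMF, 20 °C
Reagents that add atoms: tert-butyldimethylsilyl chloride, CC(C)(C)[Si](C)(C)Cl
Why: Standard silylation of the secondary alcohol.

**Step 19**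
Reactants: 28 5-bromo-2,4-dichloropyridine
Product: 29 5-bromo-2,4-bis[2-(trimethylsilyl)ethoxy]pyridine
Conditions: 2-(trimethylsilyl)ethanol (2.4 equiv), NaH (2.5 equiv), THF/DMF, 0 → 60 °C
Reagents that add atoms: 2-(trimethylsilyl)ethanol, C[Si](C)(C)CCO
Why: Double nucleophilic aromatic substitution at the 4- and 2-chloro positions, both activated by the ring nitrogen; the 5-bromo substituent is not activated and stays.

**Step 20**
Reactants: 29 5-bromo-2,4-bis[2-(trimethylsilyl)ethoxy]pyridine; 27 (4R)-4-{[tert-butyl(dimethyl)silyl]oxy}cyclohex-2-en-1-one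
Product: 32 5-[(1S,4R)-4-{[tert-butyl(dimethyl)silyl]oxy}-1-[(triethylsilyl)oxy]cyclohex-2-en-1-yl]-2,4-bis[2-(trimethylsilyl)ethoxy]pyridine, via aryllithium 30 (not isolated), via lithium alkoxide 31 (not isolated)
Conditions: n-BuLi, THF, −78 °C; then 27, −78 °C; then Et3SiOTf, −78 → 0 °C
Reagents that add atoms: triethylsilyl trifluoromethanesulfonate, CC[Si](CC)(CC)OS(=O)(=O)C(F)(F)F
Why: Bromine–lithium exchange, 1,2-addition of the aryllithium to the enone from the face opposite the silyloxy group (which sets the carbinol centre with the two oxygens cis), and silylation of the tertiary lithium alkoxide in the same flask.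

**Step 21**
Reactants: 32 the bis-silyl ether
Product: 33 5-[(1S,2R,5R,6R)-5-{[tert-butyl(dimethyl)silyl]oxy}-2-[(triethylsilyl)oxy]-7-oxabicyclo[4.1.0]heptan-2-yl]-2,4-bis[2-(trimethylsilyl)ethoxy]pyridine
Conditions: dimethyldioxirane (acetone solution), CH2Cl2, 0 °C
Reagents that add atoms: dimethyldioxirane, CC1(C)OO1
Why: Electrophilic epoxidation should occur from the face opposite the two silyloxy groups (the tertiary one pseudoaxial), which sets both epoxide centres anti to both oxygens.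

**Step 22**
Reactants: 33 the epoxide; 23 the decalin aldehyde
Product: 35 {2,4-bis[2-(trimethylsilyl)ethoxy]-5-[(1S,2R,5R,6R)-5-{[tert-butyl(dimethyl)silyl]oxy}-2-[(triethylsilyl)oxy]-7-oxabicyclo[4.1.0]heptan-2-yl]pyridin-3-yl}[(1R,2S,4aS,7S,8aR)-4,7-dimethyl-1-[(1E)-prop-1-en-1-yl]-1,2,4a,5,6,7,8,8a-octahydronaphthalen-2-yl]methanol (both carbinol epimers), via 3-lithiopyridine 34 (not isolated)
Conditions: n-BuLi (1.1 equiv), THF, −78 → −40 °C; then 23, −78 °C; aq. NH4Cl
Reagents that add atoms: none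
Why: Directed ortho-lithiation at C3, the position flanked by the two alkoxy groups, and addition of the aryllithium to the aldehyde; the carbinol configuration is irrelevant.

**Step 23**
Reactants: 35 the secondary alcohol
Product: 36 the corresponding methanone
Conditions: Dess–Martin periodinane, NaHCO3, CH2Cl2, 20 °C
Reagents that add atoms: none
Why: Dess–Martin oxidation of the secondary alcohol to the aryl ketone under buffered conditions that should not epimerise C2 or move the C3=C4 double bond.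

**Step 24**
Reactants: 36 the protected ketone
Product: 37 4-hydroxy-5-[(1S,2R,5R,6S)-2,5-dihydroxy-7-oxabicyclo[4.1.0]heptan-2-yl]-3-{[(1R,2S,4aS,7S,8aR)-4,7-dimethyl-1-[(1E)-prop-1-en-1-yl]-1,2,4a,5,6,7,8,8a-octahydronaphthalen-2-yl]carbonyl}pyridin-2(1H)-one (CNP0494338.1)
Conditions: Bu4NF (6 equiv), AcOH (6 equiv), THF, 0 → 40 °C
Reagents that add atoms: none
Why: Fluoride removes both silyl ethers and cleaves both 2-(trimethylsilyl)ethyl ethers by β-elimination, unveiling the 4-hydroxy-2-pyridone, while the acetic acid buffer should suppress Payne rearrangement of the epoxy alcohols.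

**Compound list**

1 | cyclohepta-2,6-dien-1-one | O=C1C=CCCC=C1 | starting material
2 | methylzinc (3S)-3-methylcyclohepta-1,6-dien-1-olate | C[Zn]OC1=C[C@@H](C)CCC=C1 | intermediate
3 | (6S)-6-methylcyclohept-2-en-1-one | C[C@H]1CCC=CC(=O)C1 | intermediate
4 | (4S)-4-methyl-8-oxabicyclo[5.1.0]octan-2-one (epoxide diastereomers) | C[C@H]1CCC2OC2C(=O)C1 | intermediate
5 | (4S)-4-methyl-2-oxocyclohexane-1-carbaldehyde | C[C@H]1CCC(C=O)C(=O)C1 | intermediate
6 | (5S)-5-methyl-2-[(propan-2-yloxy)methylidene]cyclohexan-1-one | C[C@H]1CCC(=COC(C)C)C(=O)C1 | intermediate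
7 | (5S)-5-methyl-2-[(propan-2-yloxy)methylidene]cyclohexan-1-ol | C[C@H]1CCC(=COC(C)C)C(O)C1 | intermediate
8 | (4S)-4-methylcyclohex-1-ene-1-carbaldehyde | C[C@H]1CCC(C=O)=CC1 | intermediate
9 | 3,3-diethoxyprop-1-yne | C#CC(OCC)OCC | starting material
10 | tributyl[(1E)-3,3-diethoxyprop-1-en-1-yl]stannane | CCCC[Sn](CCCC)(CCCC)/C=C/C(OCC)OCC | intermediate
11 | [(1E)-3,3-diethoxyprop-1-en-1-yl]lithium | [Li]/C=C/C(OCC)OCC | intermediate
12 | (2E)-4,4-diethoxy-1-[(4S)-4-methylcyclohex-1-en-1-yl]but-2-en-1-ol | C[C@H]1CCC(=CC1)C(O)/C=C/C(OCC)OCC | intermediate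
13 | (2E)-4,4-diethoxy-1-[(4S)-4-methylcyclohex-1-en-1-yl]but-2-en-1-one | C[C@H]1CCC(=CC1)C(=O)/C=C/C(OCC)OCC | intermediate
14 | dimethyl propanedioate | COC(=O)CC(=O)OC | starting material
15 | dimethyl 2-{1,1-diethoxy-4-[(4S)-4-methylcyclohex-1-en-1-yl]-4-oxobutan-2-yl}propanedioate | C[C@H]1CCC(=CC1)C(=O)CC(C(OCC)OCC)C(C(=O)OC)C(=O)OC | intermediate
16 | dimethyl (2R,4aS,7S,8aS)-2-(diethoxymethyl)-7-methyl-4-oxooctahydronaphthalene-1,1(2H)-dicarboxylate | COC(=O)C1(C(=O)OC)[C@H]2C[C@@H](C)CC[C@@H]2C(=O)C[C@H]1C(OCC)OCC | intermediate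
17 | methyl (1R,2R,4aS,7S,8aS)-2-(diethoxymethyl)-7-methyl-4-oxodecahydronaphthalene-1-carboxylate | COC(=O)[C@@H]1[C@H]2C[C@@H](C)CC[C@@H]2C(=O)C[C@H]1C(OCC)OCC | intermediate
18 | potassium C3=C4 enolate of 17 | COC(=O)[C@@H]1[C@H]2C[C@@H](C)CC[C@@H]2C(O[K])=C[C@H]1C(OCC)OCC | intermediate
19 | methyl (1R,2R,4aS,7S,8aS)-2-(diethoxymethyl)-7-methyl-4-{[(trifluoromethyl)sulfonyl]oxy}-1,2,4a,5,6,7,8,8a-octahydronaphthalene-1-carboxylate | COC(=O)[C@@H]1[C@H]2C[C@@H](C)CC[C@@H]2C(OS(=O)(=O)C(F)(F)F)=C[C@H]1C(OCC)OCC | intermediate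
20 | methyl (1R,2R,4aS,7S,8aS)-2-(diethoxymethyl)-4,7-dimethyl-1,2,4a,5,6,7,8,8a-octahydronaphthalene-1-carboxylate | COC(=O)[C@@H]1[C@H]2C[C@@H](C)CC[C@@H]2C(C)=C[C@H]1C(OCC)OCC | intermediate
21 | (1R,2R,4aS,7S,8aS)-2-(diethoxymethyl)-4,7-dimethyl-1,2,4a,5,6,7,8,8a-octahydronaphthalene-1-carbaldehyde | O=C[C@@H]1[C@H]2C[C@@H](C)CC[C@@H]2C(C)=C[C@H]1C(OCC)OCC | intermediate
22 | (1R,2S,4aS,7S,8aR)-2-(diethoxymethyl)-4,7-dimethyl-1-[(1E)-prop-1-en-1-yl]-1,2,4a,5,6,7,8,8a-octahydronaphthalene | C/C=C/[C@@H]1[C@H]2C[C@@H](C)CC[C@@H]2C(C)=C[C@H]1C(OCC)OCC | intermediate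
23 | (1R,2S,4aS,7S,8aR)-4,7-dimethyl-1-[(1E)-prop-1-en-1-yl]-1,2,4a,5,6,7,8,8a-octahydronaphthalene-2-carbaldehyde | C/C=C/[C@@H]1[C@H]2C[C@@H](C)CC[C@@H]2C(C)=C[C@H]1C=O | intermediate
24 | cyclohexa-1,3-diene | C1=CC=CCC1 | starting material
25 | 2,3-dioxabicyclo[2.2.2]oct-5-ene | C1CC2C=CC1OO2 | intermediate
26 | (4R)-4-hydroxycyclohex-2-en-1-one | O=C1CC[C@@H](O)C=C1 | intermediate
27 | (4R)-4-{[tert-butyl(dimethyl)silyl]oxy}cyclohex-2-en-1-one | O=C1CC[C@@H](O[Si](C)(C)C(C)(C)C)C=C1 | intermediate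
28 | 5-bromo-2,4-dichloropyridine | Clc1cc(Cl)c(Br)cn1 | starting material
29 | 5-bromo-2,4-bis[2-(trimethylsilyl)ethoxy]pyridine | C[Si](C)(C)CCOc1cc(OCC[Si](C)(C)C)c(Br)cn1 | intermediate
30 | {4,6-bis[2-(trimethylsilyl)ethoxy]pyridin-3-yl}lithium | C[Si](C)(C)CCOc1cc(OCC[Si](C)(C)C)c([Li])cn1 | intermediate
31 | lithium (1S,4R)-1-{4,6-bis[2-(trimethylsilyl)ethoxy]pyridin-3-yl}-4-{[tert-butyl(dimethyl)silyl]oxy}cyclohex-2-en-1-olate | C[Si](C)(C)CCOc1cc(OCC[Si](C)(C)C)ncc1[C@]1(O[Li])CC[C@@H](O[Si](C)(C)C(C)(C)C)C=C1 | intermediate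
32 | 5-[(1S,4R)-4-{[tert-butyl(dimethyl)silyl]oxy}-1-[(triethylsilyl)oxy]cyclohex-2-en-1-yl]-2,4-bis[2-(trimethylsilyl)ethoxy]pyridine | C[Si](C)(C)CCOc1cc(OCC[Si](C)(C)C)ncc1[C@]1(O[Si](CC)(CC)CC)CC[C@@H](O[Si](C)(C)C(C)(C)C)C=C1 | intermediate
33 | 5-[(1S,2R,5R,6R)-5-{[tert-butyl(dimethyl)silyl]oxy}-2-[(triethylsilyl)oxy]-7-oxabicyclo[4.1.0]heptan-2-yl]-2,4-bis[2-(trimethylsilyl)ethoxy]pyridine | C[Si](C)(C)CCOc1cc(OCC[Si](C)(C)C)ncc1[C@]1(O[Si](CC)(CC)CC)CC[C@@H](O[Si](C)(C)C(C)(C)C)[C@@H]2O[C@@H]21 | intermediate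
34 | 3-lithio derivative of 33 | C[Si](C)(C)CCOc1c([Li])c(OCC[Si](C)(C)C)ncc1[C@]1(O[Si](CC)(CC)CC)CC[C@@H](O[Si](C)(C)C(C)(C)C)[C@@H]2O[C@@H]21 | intermediate
35 | {2,4-bis[2-(trimethylsilyl)ethoxy]-5-[(1S,2R,5R,6R)-5-{[tert-butyl(dimethyl)silyl]oxy}-2-[(triethylsilyl)oxy]-7-oxabicyclo[4.1.0]heptan-2-yl]pyridin-3-yl}[(1R,2S,4aS,7S,8aR)-4,7-dimethyl-1-[(1E)-prop-1-en-1-yl]-1,2,4a,5,6,7,8,8a-octahydronaphthalen-2-yl]methanol | C/C=C/[C@@H]1[C@H]2C[C@@H](C)CC[C@@H]2C(C)=C[C@H]1C(O)c1c(OCC[Si](C)(C)C)ncc([C@]3(O[Si](CC)(CC)CC)CC[C@@H](O[Si](C)(C)C(C)(C)C)[C@@H]4O[C@@H]43)c1OCC[Si](C)(C)C | intermediate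
36 | {2,4-bis[2-(trimethylsilyl)ethoxy]-5-[(1S,2R,5R,6R)-5-{[tert-butyl(dimethyl)silyl]oxy}-2-[(triethylsilyl)oxy]-7-oxabicyclo[4.1.0]heptan-2-yl]pyridin-3-yl}[(1R,2S,4aS,7S,8aR)-4,7-dimethyl-1-[(1E)-prop-1-en-1-yl]-1,2,4a,5,6,7,8,8a-octahydronaphthalen-2-yl]methanone | C/C=C/[C@@H]1[C@H]2C[C@@H](C)CC[C@@H]2C(C)=C[C@H]1C(=O)c1c(OCC[Si](C)(C)C)ncc([C@]3(O[Si](CC)(CC)CC)CC[C@@H](O[Si](C)(C)C(C)(C)C)[C@@H]4O[C@@H]43)c1OCC[Si](C)(C)C | intermediate
37 | 4-hydroxy-5-[(1S,2R,5R,6S)-2,5-dihydroxy-7-oxabicyclo[4.1.0]heptan-2-yl]-3-{[(1R,2S,4aS,7S,8aR)-4,7-dimethyl-1-[(1E)-prop-1-en-1-yl]-1,2,4a,5,6,7,8,8a-octahydronaphthalen-2-yl]carbonyl}pyridin-2(1H)-one | C/C=C/[C@@H]1[C@H]2C[C@@H](C)CC[C@@H]2C(C)=C[C@H]1C(=O)c1c(O)c([C@]2(O)CC[C@@H](O)[C@@H]3O[C@@H]32)c[nH]c1=O | target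

**Count.** Total steps: 24. Longest linear sequence: 17 (steps 1–5, 7–15, 22–24).

**Steps most likely to fail**

Step 9. The kinetic, axial attack at C8a places the new bond trans to the C7 methyl, so the desired all-equatorial isomer depends on complete retro-Michael equilibration; the dienone may also oligomerise before that is reached. Fallback, from 8 back to 16: malonate is first added to the enal 8 alone (NaOMe cat., MeOH), where the reversible addition can be equilibrated and the isomers separated, to give dimethyl 2-[(1S,2S,5S)-2-formyl-5-methylcyclohexyl]propanedioate F4. Two equivalents of vinyllithium 11 (the first deprotonates the malonate) then give dimethyl 2-{(1S,2S,5S)-2-[(2E)-4,4-diethoxy-1-hydroxybut-2-en-1-yl]-5-methylcyclohexyl}propanedioate F5. MnO2 gives dimethyl 2-{(1S,2S,5S)-2-[(2E)-4,4-diethoxybut-2-enoyl]-5-methylcyclohexyl}propanedioate F6, and base (DBU, THF) closes the ring by intramolecular Michael addition at C2 to give 16.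

Step 21. Oxidation at the pyridine nitrogen may compete with the hindered, inductively deactivated alkene, and some attack may come from the wrong face. Fallback, from 32 back to 33: excess m-chloroperbenzoic acid is used to oxidise both sites, giving the epoxide N-oxide 5-[(1S,2R,5R,6R)-5-{[tert-butyl(dimethyl)silyl]oxy}-2-[(triethylsilyl)oxy]-7-oxabicyclo[4.1.0]heptan-2-yl]-2,4-bis[2-(trimethylsilyl)ethoxy]pyridine 1-oxide F7. Chemoselective N-deoxygenation with B2pin2 (MeCN, 60 °C) then returns 33.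

Step 3. A hydride shift may compete with the acyl shift (giving the cycloheptane-1,2-dione), fluoride may open the epoxide, and the β-keto aldehyde may self-condense. Fallback, from 4 back to 8 (still a ring contraction, steps 4 and 5 then fall away): NaBH4 reduces 4 to the epoxy alcohol (4S)-4-methyl-8-oxabicyclo[5.1.0]octan-2-ol F1, and t-BuMe2SiOTf/2,6-lutidine gives (4S)-2-{[tert-butyl(dimethyl)silyl]oxy}-4-methyl-8-oxabicyclo[5.1.0]octane F2. The bulky Lewis acid MeAl(OAr)2 (Ar = 4-bromo-2,6-di-tert-butylphenyl; CH2Cl2, −78 °C) then induces migration of the siloxy-bearing ring carbon to the ionising epoxide carbon, giving the ring-contracted β-siloxy aldehyde (4S)-2-{[tert-butyl(dimethyl)silyl]oxy}-4-methylcyclohexane-1-carbaldehyde F3. DBU eliminates the silanol to give 8.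

**Further compounds**

F1 | step 3 | (4S)-4-methyl-8-oxabicyclo[5.1.0]octan-2-ol | C[C@H]1CCC2OC2C(O)C1
F2 | step 3 | (4S)-2-{[tert-butyl(dimethyl)silyl]oxy}-4-methyl-8-oxabicyclo[5.1.0]octane | C[C@H]1CCC2OC2C(O[Si](C)(C)C(C)(C)C)C1
F3 | step 3 | (4S)-2-{[tert-butyl(dimethyl)silyl]oxy}-4-methylcyclohexane-1-carbaldehyde | C[C@H]1CCC(C=O)C(O[Si](C)(C)C(C)(C)C)C1
F4 | step 9 | dimethyl 2-[(1S,2S,5S)-2-formyl-5-methylcyclohexyl]propanedioate | COC(=O)C(C(=O)OC)[C@H]1C[C@@H](C)CC[C@@H]1C=O
F5 | step 9 | dimethyl 2-{(1S,2S,5S)-2-[(2E)-4,4-diethoxy-1-hydroxybut-2-en-1-yl]-5-methylcyclohexyl}propanedioate | COC(=O)C(C(=O)OC)[C@H]1C[C@@H](C)CC[C@@H]1C(O)/C=C/C(OCC)OCC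
F6 | step 9 | dimethyl 2-{(1S,2S,5S)-2-[(2E)-4,4-diethoxybut-2-enoyl]-5-methylcyclohexyl}propanedioate | COC(=O)C(C(=O)OC)[C@H]1C[C@@H](C)CC[C@@H]1C(=O)/C=C/C(OCC)OCC
F7 | step 21 | 5-[(1S,2R,5R,6R)-5-{[tert-butyl(dimethyl)silyl]oxy}-2-[(triethylsilyl)oxy]-7-oxabicyclo[4.1.0]heptan-2-yl]-2,4-bis[2-(trimethylsilyl)ethoxy]pyridine 1-oxide | C[Si](C)(C)CCOc1cc(OCC[Si](C)(C)C)[n+]([O-])cc1[C@]1(O[Si](CC)(CC)CC)CC[C@@H](O[Si](C)(C)C(C)(C)C)[C@@H]2O[C@@H]21
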